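**Strategy.** The synthesis rests on disconnecting the C6–C7 bond (germacranolide numbering) shared by the ten-membered carbocycle and the α-methylene lactone. The key step is an intramolecular Nozaki–Hiyama allylation: a 3-(bromomethyl)butenolide, already holding the lactone ring and C8, is reduced by CrCl2 and its γ-carbon C7 adds to a C6 aldehyde at the other end of the chain. One operation closes the ten-membered ring, sets C6 and C7, and shifts the butenolide alkene into the exocyclic C11=C13 methylene; it exploits the homoallylic alcohol array C13=C11–C7–C6–OH. The precursor is an open-chain butenolide aldehyde bearing the epoxyangelate, with the C2 ketone masked as a silyl ether.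

Key step: step 19

Assumption: atoms carry germacranolide numbers (C8 bears the lactone oxygen, C7 is the fusion carbon, C11=C13 the exo-methylene, C12 the lactone carbonyl); the C2 carbinol made in step 12 is carried as both epimers (centre left open in the SMILES) because step 21 oxidises it to the ketone.

**Step 1**
Reactants: 1 methyl angelate [methyl (Z)-2-methylbut-2-enoate]
Product: 2 (Z)-2-methylbut-2-en-1-ol
Conditions: i-Bu2AlH (2.2 equiv), CH2Cl2, −78 to 0 °C; Rochelle salt work-up
Reagents that add atoms: none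
Why: i-Bu2AlH reduces the ester to the primary allylic alcohol (1,2-reduction of an enoate) and leaves the Z-trisubstituted alkene untouched.

**Step 2**
Reactants: 2 (Z)-2-methylbut-2-en-1-ol
Product: 3 [(2S,3R)-2,3-dimethyloxiran-2-yl]methanol
Conditions: Ti(Oi-Pr)4 (10 mol %), L-(+)-diethyl tartrate (12 mol %), t-BuOOH, 4 Å MS, CH2Cl2, −20 °C
Reagents that add atoms: tert-butyl hydroperoxide CC(C)(C)OO
Why: Katsuki–Sharpless asymmetric epoxidation: the titanium L-(+)-tartrate complex delivers oxygen to the enantioface that gives 2S epoxy alcohols, and the stereospecific syn addition to the Z-alkene keeps the two methyl groups trans, so C2 (S) and C3 (R) are set together.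

**Step 3**
Reactants: 3 [(2S,3R)-2,3-dimethyloxiran-2-yl]methanol
Product: 4 (2R,3R)-2,3-dimethyloxirane-2-carboxylic acid
Conditions: RuCl3·xH2O (2 mol %), NaIO4, CCl4/MeCN/H2O, rt
Reagents that add atoms: water O
Why: Catalytic RuO4 (from RuCl3 and NaIO4) oxidises the primary alcohol through the aldehyde hydrate to the acid without opening the epoxide; the C2 label changes from S to R only because the substituent priorities change.

**Step 4**
Reactants: 5 2-[(4-methoxybenzyl)oxy]acetaldehyde; 6 trans-2-butene
Product: 8 (2R,3R)-1-[(4-methoxybenzyl)oxy]-3-methylpent-4-en-2-ol, via borinate ester 7 (not isolated)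
Conditions: 6, KOt-Bu, n-BuLi, THF, −78 to −45 °C; (+)-Ipc2BOMe, −78 °C; BF3·OEt2; 5, −78 °C; then NaOH, H2O2, 0 °C to rt
Reagents that add atoms: none
Why: Brown crotylboration: the (E)-crotylborane made from 6 adds through a closed chair transition state, so the E geometry gives the anti methyl/hydroxyl relation and the isopinocampheyl groups of the (+)-Ipc2BOMe series select the aldehyde face that gives 2R,3R; oxidative work-up cleaves borinate 7.

**Step 5**
Reactants: 8 (2R,3R)-1-[(4-methoxybenzyl)oxy]-3-methylpent-4-en-2-ol; 4 (2R,3R)-2,3-dimethyloxirane-2-carboxylic acid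
Product: 9 (2R,3R)-1-[(4-methoxybenzyl)oxy]-3-methylpent-4-en-2-yl (2R,3R)-2,3-dimethyloxirane-2-carboxylate
Conditions: 2-methyl-6-nitrobenzoic anhydride, Et3N, DMAP, CH2Cl2, rt
Reagents that add atoms: none
Why: Shiina esterification: the mixed anhydride is transferred by DMAP to the hindered secondary alcohol with no change at any stereocentre, and the minor enantiomer of 8 becomes a separable diastereomer.

**Step 6**
Reactants: 9 the pent-4-enyl epoxyangelate from step 5
Product: 11 (2R,3R)-5-hydroxy-1-[(4-methoxybenzyl)oxy]-3-methylpentan-2-yl (2R,3R)-2,3-dimethyloxirane-2-carboxylate, via alkylborane 10 (not isolated)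
Conditions: 9-BBN, THF, 0 °C to rt; then H2O2, aq. NaOAc, 0 °C to rt
Reagents that add atoms: hydrogen peroxide OO
Why: Hydroboration–oxidation: 9-BBN adds anti-Markovnikov to the terminal alkene and tolerates ester and epoxide, and buffered peroxide oxidises the C–B bond to the primary alcohol without saponification.

**Step 7**
Reactants: 11 the primary alcohol from step 6
Product: 12 (2R,3R)-1-[(4-methoxybenzyl)oxy]-3-methyl-5-oxopentan-2-yl (2R,3R)-2,3-dimethyloxirane-2-carboxylate
Conditions: TEMPO (10 mol %), PhI(OAc)2, CH2Cl2, rt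
Reagents that add atoms: none
Why: TEMPO-catalysed oxidation with PhI(OAc)2 stops at the aldehyde, and the stereocentres at the β and γ positions cannot epimerise.

**Step 8**
Reactants: 13 (R)-epichlorohydrin; 14 trimethylsilylacetylene
Product: 15 (R)-1-chloro-5-(trimethylsilyl)pent-4-yn-2-ol
Conditions: 14, n-BuLi, THF, −78 °C; BF3·OEt2; then 13, −78 °C
Reagents that add atoms: none
Why: Yamaguchi–Hirao alkynylation: the BF3-activated epoxide is opened by the lithium acetylide at its unsubstituted carbon, so the stereocentre is not touched.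

**Step 9**
Reactants: 15 (R)-1-chloro-5-(trimethylsilyl)pent-4-yn-2-ol
Product: 18 (R)-hex-1-en-5-yn-3-ol, via silyl epoxide 16 (not isolated), via silyl enynol 17 (not isolated)
Conditions: Me3S+ I− (4 equiv), n-BuLi (3.8 equiv), THF, −20 °C to rt; then MeOH, K2CO3, rt
Reagents that add atoms: trimethylsulfonium iodide C[S+](C)C.[I-]
Why: The ylide first closes the chlorohydrin to epoxide 16, then opens it at the terminal carbon, and the sulfonium betaine eliminates dimethyl sulfide (one-carbon epoxide-to-allylic-alcohol homologation with the Corey–Chaykovsky ylide), after which methanolic carbonate removes the alkynyl silane; the carbinol C–O bond is never broken.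

**Step 10**
Reactants: 18 (R)-hex-1-en-5-yn-3-ol
Product: 21 (R,Z)-6-iodo-5-methylhexa-1,5-dien-3-ol, via E-alkenylalane 19 (not isolated), via cyclic Z-alkenylalane 20 (not isolated)
Conditions: Me3Al (3 equiv), Cp2ZrCl2 (25 mol %), (CH2Cl)2, rt; then reflux; then I2, THF, −30 to 0 °C
Reagents that add atoms: trimethylaluminium C[Al](C)C; iodine II
Why: Negishi zirconium-catalysed carboalumination adds CH3 and Al syn across the alkyne (19), heating lets the alkenylalane isomerise to the alkoxide-chelated Z isomer 20 (anti-carbometalation of homopropargylic alcohols), and iodinolysis with retention gives the Z iodide; the unactivated vinyl group should not react with Me3Al/Cp2ZrCl2.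

**Step 11**
Reactants: 21 (R,Z)-6-iodo-5-methylhexa-1,5-dien-3-ol
Product: 22 (R,Z)-triethyl[(6-iodo-5-methylhexa-1,5-dien-3-yl)oxy]silane
Conditions: Et3SiCl, imidazole, CH2Cl2, 0 °C
Reagents that add atoms: chlorotriethylsilane CC[Si](Cl)(CC)CC
Why: Standard silylation of the secondary allylic alcohol; the triethylsilyl group is chosen so that it can later be removed beside a tert-butyldimethylsilyl ether.

**Step 12**
Reactants: 22 the Z-alkenyl iodide triethylsilyl ether; 12 the aldehyde from step 7
Product: 24 (2R,3R,6Z,9R)-5-hydroxy-1-[(4-methoxybenzyl)oxy]-3,7-dimethyl-9-[(triethylsilyl)oxy]undeca-6,10-dien-2-yl (2R,3R)-2,3-dimethyloxirane-2-carboxylate (both epimers at the carbinol that is C2 of the target), via alkenylchromium 23 (not isolated)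
Conditions: CrCl2 (4 equiv), NiCl2 (1 mol %), DMSO, rt
Reagents that add atoms: none
Why: Nozaki–Hiyama–Kishi coupling: zerovalent nickel inserts into the C–I bond with retention of the Z geometry, transmetalation gives alkenylchromium 23 (trivalent chromium), and this adds only to the aldehyde in the presence of ester, epoxide and silyl ether; the new C2 carbinol is not controlled and need not be.

**Step 13**
Reactants: 24 the C2 allylic alcohol
Product: 25 the C2 tert-butyldimethylsilyl ether of 24 (C8 still triethylsilyl)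
Conditions: t-BuMe2SiCl, imidazole, DMF, rt
Reagents that add atoms: tert-butyldimethylsilyl chloride CC(C)(C)[Si](C)(C)Cl
Why: Silylation of the only free hydroxyl masks the C2 oxygen, so that no C2 ketone is present during the ring closure.

**Step 14**
Reactants: 25 the bis-silyl ether
Product: 26 the C8 alcohol (C2 tert-butyldimethylsilyl ether kept)
Conditions: PPTS (cat.), MeOH/CH2Cl2, 0 °C
Reagents that add atoms: none
Why: Acid-catalysed methanolysis removes the triethylsilyl ether far faster than the tert-butyldimethylsilyl ether (selective desilylation), freeing only the C8 hydroxyl.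

**Step 15**
Reactants: 26 the C8 alcohol; 27 2-(bromomethyl)acrylic acid
Product: 28 the C8 2-(bromomethyl)acrylate ester of 26
Conditions: DCC, DMAP (5 mol %), CH2Cl2, −20 to 0 °C
Reagents that add atoms: none
Why: Steglich esterification at low temperature with little DMAP should acylate the C8 alcohol faster than the amine can attack the allylic bromide of 27.

**Step 16**
Reactants: 28 the diene ester
Product: 29 the (R)-3-(bromomethyl)furan-2(5H)-one whose C5 side chain carries the Z-alkene, the C2 silyl ether, the C4 methyl, the C5 epoxyangelate and the C6 4-methoxybenzyl ether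
Conditions: (H2IMes)(PCy3)Cl2Ru=CHPh (second-generation Grubbs catalyst, 10 mol %), toluene, 80 °C, argon sparge
Reagents that add atoms: none
Why: Ring-closing metathesis: the ruthenium alkylidene forms at the monosubstituted C7 vinyl group and closes onto the acrylate alkene to give the five-membered α-substituted butenolide with loss of ethylene, the trisubstituted C1=C10 alkene being inert; C8 is not affected.

**Step 17**
Reactants: 29 the butenolide 4-methoxybenzyl ether
Product: 30 the C6 primary alcohol
Conditions: DDQ, CH2Cl2/pH 7 buffer, 0 °C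
Reagents that add atoms: none
Why: Oxidative cleavage of the 4-methoxybenzyl ether by DDQ under buffered conditions frees the primary C6 alcohol without acid or base, which limits acyl migration from O5.

**Step 18**
Reactants: 30 the C6 primary alcohol
Product: 31 the C6 aldehyde (α-acyloxy aldehyde with the bromomethyl butenolide at the other chain end)
Conditions: Dess–Martin periodinane, NaHCO3, CH2Cl2, 0 °C; used crude
Reagents that add atoms: none
Why: Dess–Martin oxidation under buffered conditions gives the α-acyloxy aldehyde without epimerisation at C5 and leaves the allylic bromide intact.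

**Step 19**
Reactants: 31 the bromomethyl butenolide aldehyde
Product: 33 the ten-membered α-methylene lactone with C6–OH and the C2 tert-butyldimethylsilyl ether, via allylchromium 32 (not isolated)
Conditions: CrCl2 (10 equiv), THF/DMF, rt, syringe-pump addition of 31 (final 2 mM); aqueous NH4Cl work-up
Reagents that add atoms: none
Why: CrCl2 reduces the allylic bromide by two one-electron transfers to allylchromium 32 (trivalent chromium on C13), whose γ-carbon C7 adds to the C6 aldehyde through a closed six-membered Zimmerman–Traxler transition state; this is a Nozaki–Hiyama allylation, and the closest known cases are chromium-mediated additions of 3-(bromomethyl)furan-2(5H)-ones to aldehydes and intramolecular allyl bromide–aldehyde closures of ten-membered germacrane rings. The ten-membered ring closes by 10-exo-trig attack on the aldehyde with allylic transposition (SE2′), so the endocyclic butenolide alkene becomes the C11=C13 exo-methylene and the lactone ring is never opened. C7 is controlled by C8: the chain should reach C7 on the face opposite to the C8–C9 bond, because syn attack would force a nearly eclipsed C6–C7–C8–C9 torsion inside the forming medium ring, and this gives the trans-fused lactone. C6 is controlled by the chair transition state, in which C8 is locked trans to the CH2–Cr carbon by the five-membered ring (an E-type γ-substituent) and C5 sits equatorial, giving the anti 6R,7R arrangement. The step needs chemoselectivity for the aldehyde, which holds because esters, lactone and epoxide do not react with allylchromium reagents and because C2 is a silyl ether (a free C2 ketone would be attacked by C7 in a six-membered closure). It also needs the ring torsion to override the Felkin preference of the α-acyloxy aldehyde, and high dilution to suppress oligomers.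

**Step 20**
Reactants: 33 the macrocyclic silyl ether
Product: 34 the macrocyclic C2,C6-diol
Conditions: HF·pyridine, pyridine, THF, 0 °C to rt
Reagents that add atoms: none
Why: Fluoride-mediated desilylation with pyridine-buffered HF removes the allylic silyl ether without opening the epoxide or adding to the α-methylene lactone.

**Step 21**
Reactants: 34 the macrocyclic diol
Product: 35 Vicolide D
Conditions: MnO2 (activated, excess), CH2Cl2, rt
Reagents that add atoms: none
Why: MnO2 oxidises only the allylic C2 alcohol (both epimers) to the enone, the homoallylic C6 alcohol being inert, and the ten-membered ring holds the Z geometry of C1=C10.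

**Compound list**
1 | methyl angelate | C/C=C(/C)C(=O)OC | starting material
2 | (Z)-2-methylbut-2-en-1-ol | C/C=C(/C)CO | intermediate
3 | [(2S,3R)-2,3-dimethyloxiran-2-yl]methanol | OC[C@]1(C)O[C@@H]1C | intermediate
4 | (2R,3R)-2,3-dimethyloxirane-2-carboxylic acid | OC(=O)[C@]1(C)O[C@@H]1C | intermediate
5 | 2-[(4-methoxybenzyl)oxy]acetaldehyde | COc1ccc(COCC=O)cc1 | starting material
6 | trans-2-butene | C/C=C/C | starting material
7 | diisopinocampheylborinate of 8 | C=C[C@@H](C)[C@H](COCc1ccc(OC)cc1)OB([C@H]1C[C@H]2C[C@@H]([C@@H]1C)C2(C)C)[C@H]1C[C@H]2C[C@@H]([C@@H]1C)C2(C)C | intermediate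
8 | (2R,3R)-1-[(4-methoxybenzyl)oxy]-3-methylpent-4-en-2-ol | C=C[C@@H](C)[C@@H](O)COCc1ccc(OC)cc1 | intermediate
9 | (2R,3R)-1-[(4-methoxybenzyl)oxy]-3-methylpent-4-en-2-yl (2R,3R)-2,3-dimethyloxirane-2-carboxylate | C=C[C@@H](C)[C@@H](OC(=O)[C@]1(C)O[C@@H]1C)COCc1ccc(OC)cc1 | intermediate
10 | B-alkyl-9-borabicyclo[3.3.1]nonane from 9 | C1CC2CCCC(C1)B2CC[C@@H](C)[C@@H](OC(=O)[C@]1(C)O[C@@H]1C)COCc1ccc(OC)cc1 | intermediate
11 | (2R,3R)-5-hydroxy-1-[(4-methoxybenzyl)oxy]-3-methylpentan-2-yl (2R,3R)-2,3-dimethyloxirane-2-carboxylate | OCC[C@@H](C)[C@@H](OC(=O)[C@]1(C)O[C@@H]1C)COCc1ccc(OC)cc1 | intermediate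
12 | (2R,3R)-1-[(4-methoxybenzyl)oxy]-3-methyl-5-oxopentan-2-yl (2R,3R)-2,3-dimethyloxirane-2-carboxylate | O=CC[C@@H](C)[C@@H](OC(=O)[C@]1(C)O[C@@H]1C)COCc1ccc(OC)cc1 | intermediate
13 | (R)-epichlorohydrin | ClC[C@H]1CO1 | starting material
14 | trimethylsilylacetylene | C#C[Si](C)(C)C | starting material
15 | (R)-1-chloro-5-(trimethylsilyl)pent-4-yn-2-ol | ClC[C@H](O)CC#C[Si](C)(C)C | intermediate
16 | (R)-trimethyl[3-(oxiran-2-yl)prop-1-yn-1-yl]silane | C[Si](C)(C)C#CC[C@@H]1CO1 | intermediate
17 | (R)-6-(trimethylsilyl)hex-1-en-5-yn-3-ol | C=C[C@H](O)CC#C[Si](C)(C)C | intermediate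
18 | (R)-hex-1-en-5-yn-3-ol | C=C[C@H](O)CC#C | intermediate
19 | E-alkenyl(dimethyl)alane, O-dimethylaluminium alkoxide of the carboalumination product | C=C[C@H](O[Al](C)C)C/C(C)=C/[Al](C)C | intermediate
20 | six-membered Z-alkenylalane alkoxide chelate | C=C[C@H]1C/C(C)=C\[Al](C)O1 | intermediate
21 | (R,Z)-6-iodo-5-methylhexa-1,5-dien-3-ol | C=C[C@H](O)C/C(C)=C\I | intermediate
22 | (R,Z)-triethyl[(6-iodo-5-methylhexa-1,5-dien-3-yl)oxy]silane | C=C[C@H](O[Si](CC)(CC)CC)C/C(C)=C\I | intermediate
23 | Z-alkenylchromium dichloride from 22 | C=C[C@H](O[Si](CC)(CC)CC)C/C(C)=C\[Cr](Cl)Cl | intermediate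
24 | open-chain C2 allylic alcohol (both C2 epimers; C8–OTES, C5 epoxyangelate, C6–OPMB) | C=C[C@H](O[Si](CC)(CC)CC)C/C(C)=C\C(O)C[C@@H](C)[C@@H](OC(=O)[C@]1(C)O[C@@H]1C)COCc1ccc(OC)cc1 | intermediate
25 | C2–OTBS, C8–OTES bis-silyl ether | C=C[C@H](O[Si](CC)(CC)CC)C/C(C)=C\C(O[Si](C)(C)C(C)(C)C)C[C@@H](C)[C@@H](OC(=O)[C@]1(C)O[C@@H]1C)COCc1ccc(OC)cc1 | intermediate
26 | C8 alcohol, C2–OTBS | C=C[C@H](O)C/C(C)=C\C(O[Si](C)(C)C(C)(C)C)C[C@@H](C)[C@@H](OC(=O)[C@]1(C)O[C@@H]1C)COCc1ccc(OC)cc1 | intermediate
27 | 2-(bromomethyl)acrylic acid | OC(=O)C(=C)CBr | starting material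
28 | C8 2-(bromomethyl)acrylate of 26 | C=C[C@H](OC(=O)C(=C)CBr)C/C(C)=C\C(O[Si](C)(C)C(C)(C)C)C[C@@H](C)[C@@H](OC(=O)[C@]1(C)O[C@@H]1C)COCc1ccc(OC)cc1 | intermediate
29 | (R)-3-(bromomethyl)butenolide, C6–OPMB | BrCC1=C[C@@H](C/C(C)=C\C(O[Si](C)(C)C(C)(C)C)C[C@@H](C)[C@@H](OC(=O)[C@]2(C)O[C@@H]2C)COCc2ccc(OC)cc2)OC1=O | intermediate
30 | (R)-3-(bromomethyl)butenolide, C6–OH | BrCC1=C[C@@H](C/C(C)=C\C(O[Si](C)(C)C(C)(C)C)C[C@@H](C)[C@@H](OC(=O)[C@]2(C)O[C@@H]2C)CO)OC1=O | intermediate
31 | (R)-3-(bromomethyl)butenolide C6 aldehyde | BrCC1=C[C@@H](C/C(C)=C\C(O[Si](C)(C)C(C)(C)C)C[C@@H](C)[C@@H](OC(=O)[C@]2(C)O[C@@H]2C)C=O)OC1=O | intermediate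
32 | allylchromium dichloride from 31 | Cl[Cr](Cl)CC1=C[C@@H](C/C(C)=C\C(O[Si](C)(C)C(C)(C)C)C[C@@H](C)[C@@H](OC(=O)[C@]2(C)O[C@@H]2C)C=O)OC1=O | intermediate
33 | macrocyclic α-methylene lactone, C2–OTBS, C6–OH | C=C1C(=O)O[C@@H]2C/C(C)=C\C(O[Si](C)(C)C(C)(C)C)C[C@@H](C)[C@@H](OC(=O)[C@]3(C)O[C@@H]3C)[C@H](O)[C@@H]12 | intermediate
34 | macrocyclic C2,C6-diol | C=C1C(=O)O[C@@H]2C/C(C)=C\C(O)C[C@@H](C)[C@@H](OC(=O)[C@]3(C)O[C@@H]3C)[C@H](O)[C@@H]12 | intermediate
35 | Vicolide D | C=C1C(=O)O[C@@H]2C/C(C)=C\C(=O)C[C@@H](C)[C@@H](OC(=O)[C@]3(C)O[C@@H]3C)[C@H](O)[C@@H]12 | target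

**Step count.** Total: 21 steps. Longest linear sequence: 16 steps (1–3, 5–7, 12–21).

**Steps most likely to fail**

Step 19. The chain may attack the butenolide face syn to C9, or the Felkin bias of the α-acyloxy aldehyde may favour a transition state that gives the C6 epimer; slow closure would also let oligomerisation and protonation of the allylchromium compete. The fallback sets C6 and C7 in an intermolecular chromium-mediated addition, where the butenolide face is ruled by C8 alone, and closes the ten-membered ring afterwards at C1–C2. It sets out from 21 and 11 and comes back at 34. From 21, esterification with 27 (DCC, cat. DMAP) should give (R,Z)-6-iodo-5-methylhexa-1,5-dien-3-yl 2-(bromomethyl)acrylate F1, and ring-closing metathesis the iodo butenolide (R)-3-(bromomethyl)-5-[(Z)-3-iodo-2-methylallyl]furan-2(5H)-one F2. From 11, Et3SiCl/imidazole gives the C2 triethylsilyl ether F3, DDQ the C6 alcohol F4 and Dess–Martin periodinane the C6 aldehyde F5. CrCl2 without nickel (the alkenyl iodide stays inert) joins F2 and F5 to the open-chain α-methylene lactone F6, with attack anti to the C8 substituent through a chair transition state. t-BuMe2SiOTf/2,6-lutidine gives the C6 silyl ether F7, PPTS/MeOH the primary C2 alcohol F8 and Dess–Martin periodinane the C2 aldehyde F9. An intramolecular Nozaki–Hiyama–Kishi reaction (CrCl2, cat. NiCl2, DMSO, high dilution) then closes the ring to the macrocyclic C2 alcohol F10, and HF·pyridine gives 34, which enters step 21.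

Step 16. The ruthenium alkylidene may close only slowly onto the hindered, electron-poor acrylate alkene while the allylic bromide is lost; the same bromide may already be attacked by DMAP in step 15. The fallback separates ring closure from bromide installation; it sets out from 26 and comes back at 29. Commercial ethyl 2-(hydroxymethyl)acrylate is silylated to ethyl 2-{[(tert-butyldimethylsilyl)oxy]methyl}acrylate F11 and saponified (LiOH) to 2-{[(tert-butyldimethylsilyl)oxy]methyl}acrylic acid F12. Esterification of 26 with F12 (DCC, DMAP) gives the diene ester F13, and ring-closing metathesis the 3-(silyloxymethyl)butenolide F14. HF·pyridine at 0 °C should remove the primary allylic silyl ether before the secondary one and give the 3-(hydroxymethyl)butenolide F15, and CBr4/PPh3 converts it into 29.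

Step 10. The E-to-Z isomerisation of the alkenylalane may stay incomplete, or the allylic alkoxide and the vinyl group may be degraded during the long heating with Me3Al. The fallback carries out the carbometalation before the vinyl group exists; it sets out from 15 and comes back at 21. Bu4NF buffered with AcOH removes the alkynyl silane to give (R)-1-chloropent-4-yn-2-ol F16. The same Negishi sequence (Me3Al, Cp2ZrCl2; heat; I2) gives (R,Z)-1-chloro-5-iodo-4-methylpent-4-en-2-ol F17. Dimethylsulfonium methylide (Me3S+ I−, n-BuLi) then converts the chlorohydrin through its epoxide into 21.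

**Further compounds**
F1 | step 19 | (R,Z)-6-iodo-5-methylhexa-1,5-dien-3-yl 2-(bromomethyl)acrylate | C=C[C@H](OC(=O)C(=C)CBr)C/C(C)=C\I
F2 | step 19 | (R)-3-(bromomethyl)-5-[(Z)-3-iodo-2-methylallyl]furan-2(5H)-one | BrCC1=C[C@@H](C/C(C)=C\I)OC1=O
F3 | step 19 | C2 triethylsilyl ether of 11 | CC[Si](CC)(CC)OCC[C@@H](C)[C@@H](OC(=O)[C@]1(C)O[C@@H]1C)COCc1ccc(OC)cc1
F4 | step 19 | C6 alcohol from F3 | CC[Si](CC)(CC)OCC[C@@H](C)[C@@H](OC(=O)[C@]1(C)O[C@@H]1C)CO
F5 | step 19 | C6 aldehyde from F4 | CC[Si](CC)(CC)OCC[C@@H](C)[C@@H](OC(=O)[C@]1(C)O[C@@H]1C)C=O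
F6 | step 19 | open-chain α-methylene lactone, C6–OH, C2–OTES, Z-alkenyl iodide | C=C1C(=O)O[C@H](C/C(C)=C\I)[C@H]1[C@@H](O)[C@H](OC(=O)[C@]2(C)O[C@@H]2C)[C@H](C)CCO[Si](CC)(CC)CC
F7 | step 19 | C6 tert-butyldimethylsilyl ether of F6 | C=C1C(=O)O[C@H](C/C(C)=C\I)[C@H]1[C@@H](O[Si](C)(C)C(C)(C)C)[C@H](OC(=O)[C@]2(C)O[C@@H]2C)[C@H](C)CCO[Si](CC)(CC)CC
F8 | step 19 | primary C2 alcohol from F7 | C=C1C(=O)O[C@H](C/C(C)=C\I)[C@H]1[C@@H](O[Si](C)(C)C(C)(C)C)[C@H](OC(=O)[C@]2(C)O[C@@H]2C)[C@H](C)CCO
F9 | step 19 | C2 aldehyde from F8 | C=C1C(=O)O[C@H](C/C(C)=C\I)[C@H]1[C@@H](O[Si](C)(C)C(C)(C)C)[C@H](OC(=O)[C@]2(C)O[C@@H]2C)[C@H](C)CC=O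
F10 | step 19 | macrocyclic C2 alcohol, C6–OTBS | C=C1C(=O)O[C@@H]2C/C(C)=C\C(O)C[C@@H](C)[C@@H](OC(=O)[C@]3(C)O[C@@H]3C)[C@H](O[Si](C)(C)C(C)(C)C)[C@@H]12
F11 | step 16 | ethyl 2-{[(tert-butyldimethylsilyl)oxy]methyl}acrylate | CCOC(=O)C(=C)CO[Si](C)(C)C(C)(C)C
F12 | step 16 | 2-{[(tert-butyldimethylsilyl)oxy]methyl}acrylic acid | OC(=O)C(=C)CO[Si](C)(C)C(C)(C)C
F13 | step 16 | C8 ester of 26 with F12 | C=C[C@H](OC(=O)C(=C)CO[Si](C)(C)C(C)(C)C)C/C(C)=C\C(O[Si](C)(C)C(C)(C)C)C[C@@H](C)[C@@H](OC(=O)[C@]1(C)O[C@@H]1C)COCc1ccc(OC)cc1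
F14 | step 16 | 3-(silyloxymethyl)butenolide | CC(C)(C)[Si](C)(C)OCC1=C[C@@H](C/C(C)=C\C(O[Si](C)(C)C(C)(C)C)C[C@@H](C)[C@@H](OC(=O)[C@]2(C)O[C@@H]2C)COCc2ccc(OC)cc2)OC1=O
F15 | step 16 | 3-(hydroxymethyl)butenolide | OCC1=C[C@@H](C/C(C)=C\C(O[Si](C)(C)C(C)(C)C)C[C@@H](C)[C@@H](OC(=O)[C@]2(C)O[C@@H]2C)COCc2ccc(OC)cc2)OC1=O
F16 | step 10 | (R)-1-chloropent-4-yn-2-ol | ClC[C@H](O)CC#C
F17 | step 10 | (R,Z)-1-chloro-5-iodo-4-methylpent-4-en-2-ol | ClC[C@H](O)C/C(C)=C\I
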